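**Retrosynthetic overview**

1. Locants: the side chain is counted from C1' (the CH2 on the six-membered ring) to C16'. The E alkenes are C2'=C3' and C6'=C7', C10' is the secondary carbinol, C11' the tertiary carbinol, and C14'=C15' the prenyl end.
2. End game, read backwards: hydrolysis of a C10'/C11' dioxolane, oxidative demethylation of a 1,4-dimethoxybenzene ring to the quinone ring, and stereoretentive exchange of a C7'–Cl bond for the C7' methyl group.
3. Key disconnection C7'–C8': a one-flask hydroboration and site-selective B-alkyl Suzuki–Miyaura monocoupling. It joins a vinyl dioxolane (C8'–C16', both stereocentres) to an aryl-bearing 1,1-dichloroalkene Cl2C7'=C6'H (ring plus C1'–C7').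
4. Enabling feature: C7' is a fully substituted sp2 carbon whose two carbon ligands, C8' and CH3, differ only in lying trans or cis to the C5' methylene on C6'. In Cl2C7'=C6'H–C5'H2 this becomes a steric difference between two C–Cl bonds, so a precursor with no alkene geometry delivers the 6'E alkene. C8'=C9', next to the dioxolane ring, is the only monosubstituted alkene and alone takes up boron.
5. Fragments and rings: nerol gives C9'–C16' (asymmetric epoxidation, then Payne shift and ylide homologation add C8' and set C10'/C11'). Geranyl acetate gives C1'–C6' (alkene cleavage; dichloromethylenation adds C7') and is joined to an aryl Grignard reagent. No ring of the target is built, since the six-membered ring enters as benzene; the temporary rings form in the order oxirane, then dioxolane.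

Key step: step 12

Remark on the chemistry: the oxirane carbon made in step 4 is left racemic because step 5 destroys it. Nerol, geranyl acetate and 4-methoxy-2-methylphenol are taken as commercial.

**Route**

Step 1
Reactants: 1 nerol
Product: 2 (2R,3S)-2,3-epoxynerol
Conditions: Ti(OiPr)4 (10 mol %), D-(−)-diethyl tartrate (12 mol %), t-BuOOH, 4 Å MS, CH2Cl2, −20 °C
Reagents that add atoms: tert-butyl hydroperoxide CC(C)(C)OO
Why: Sharpless asymmetric epoxidation: the allylic OH binds to the complex formed from Ti(OiPr)4 and the tartrate, so only the C2=C3 alkene is oxidised, and the D-(−)-tartrate directs oxygen to the face that gives the 2R,3S oxirane (these carbons become C10' and C11').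

Step 2
Reactants: 2 (2R,3S)-2,3-epoxynerol
Product: 5 (3S,4S)-4,8-dimethylnona-1,7-diene-3,4-diol, via Payne isomer 3 (not isolated), via sulfonium betaine 4 (not isolated)
Conditions: Me3S+ I− (4 equiv), n-BuLi (3.8 equiv), THF, −10 °C to rt
Reagents that add atoms: trimethylsulfonium iodide C[S+](C)C.[I-]
Why: Payne rearrangement followed by sulfonium-ylide homologation of a terminal epoxide to an allylic alcohol: the C1 alkoxide opens the oxirane at C2 with inversion while the C3–O bond is untouched, the ylide attacks the unhindered CH2 of terminal oxirane 3 and so drains the equilibrium, and betaine 4 loses Me2S by ylide-mediated elimination, which should leave both carbinol carbons S.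

Step 3
Reactants: 5 (3S,4S)-4,8-dimethylnona-1,7-diene-3,4-diol
Product: 6 (4S,5S)-5-ethenyl-2,2,4-trimethyl-4-(4-methylpent-3-en-1-yl)-1,3-dioxolane
Conditions: 2,2-dimethoxypropane, PPTS (cat.), CH2Cl2, rt
Reagents that add atoms: 2,2-dimethoxypropane COC(C)(C)OC
Why: Acid-catalysed transketalisation closes the five-membered dioxolane ring over both hydroxyl groups without breaking a C–O bond at either stereocentre.

Step 4
Reactants: 7 geranyl acetate
Product: 8 6,7-epoxygeranyl acetate (racemic at the oxirane CH)
Conditions: mCPBA (1.0 equiv), NaHCO3, CH2Cl2, 0 °C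
Reagents that add atoms: 3-chloroperoxybenzoic acid OOC(=O)c1cccc(Cl)c1
Why: Prilezhaev epoxidation picks the electron-rich C6=C7 alkene because the C2=C3 alkene is deactivated by the allylic acetate; the new stereocentre needs no control since step 5 removes it.

Step 5
Reactants: 8 6,7-epoxygeranyl acetate
Product: 10 (2E)-3-methyl-6-oxohex-2-en-1-yl acetate, via diol 9 (not isolated)
Conditions: H5IO6 (1.2 equiv), THF/H2O, 0 °C
Reagents that add atoms: none
Why: Acid-promoted hydration of the oxirane and Malaprade glycol cleavage in one flask turn C6 into the aldehyde carbon and leave the allylic acetate and the E alkene alone.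

Step 6
Reactants: 10 (2E)-3-methyl-6-oxohex-2-en-1-yl acetate
Product: 11 (2E)-7,7-dichloro-3-methylhepta-2,6-dien-1-yl acetate
Conditions: PPh3 (3 equiv), BrCCl3 (1.5 equiv), CH2Cl2, 0 °C to rt
Reagents that add atoms: bromotrichloromethane ClC(Cl)(Cl)Br
Why: Wittig-type dichloromethylenation with Ph3P=CCl2 made in the flask converts the aldehyde into the 1,1-dichloroalkene, which has no geometry to control, under neutral conditions that spare the acetate.

Step 7
Reactants: 11 (2E)-7,7-dichloro-3-methylhepta-2,6-dien-1-yl acetate
Product: 12 (2E)-7,7-dichloro-3-methylhepta-2,6-dien-1-ol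
Conditions: K2CO3 (0.2 equiv), MeOH, rt
Reagents that add atoms: none
Why: Base-catalysed transesterification (Zemplén type) removes the acetate, and the dichloroalkene is inert to carbonate in methanol.

Step 8
Reactants: 12 (2E)-7,7-dichloro-3-methylhepta-2,6-dien-1-ol
Product: 13 (5E)-7-bromo-1,1-dichloro-5-methylhepta-1,5-diene
Conditions: CBr4, PPh3, CH2Cl2, 0 °C
Reagents that add atoms: tetrabromomethane BrC(Br)(Br)Br
Why: The Appel reaction replaces the primary allylic OH by bromide through SN2 under neutral conditions, which should keep the E alkene and avoid allylic transposition.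

Step 9
Reactants: 14 4-methoxy-2-methylphenol
Product: 15 2-bromo-4-methoxy-6-methylphenol
Conditions: NBS (1.0 equiv), CH2Cl2, 0 °C, dark
Reagents that add atoms: N-bromosuccinimide O=C1CCC(=O)N1Br
Why: In this electrophilic aromatic bromination the free OH is the strongest director, its para position is blocked by OMe and one ortho position by CH3, so bromine should enter the remaining ortho carbon.

Step 10
Reactants: 15 2-bromo-4-methoxy-6-methylphenol
Product: 16 1-bromo-2,5-dimethoxy-3-methylbenzene
Conditions: MeI, K2CO3, acetone, reflux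
Reagents that add atoms: iodomethane CI
Why: Williamson ether synthesis masks the phenol so that the ring enters the organometallic steps as a hydroquinone dimethyl ether.

Step 11
Reactants: 16 1-bromo-2,5-dimethoxy-3-methylbenzene; 13 (5E)-7-bromo-1,1-dichloro-5-methylhepta-1,5-diene
Product: 18 1-[(2E)-7,7-dichloro-3-methylhepta-2,6-dien-1-yl]-2,5-dimethoxy-3-methylbenzene, via arylmagnesium bromide 17 (not isolated)
Conditions: 16, Mg turnings, THF, 40 °C; then CuI (10 mol %), 13, THF, −20 to 0 °C
Reagents that add atoms: none
Why: In this copper-catalysed allylation of an aryl Grignard reagent, attack at the primary CH2–Br carbon (SN2) is favoured over the fully substituted gamma carbon, the E alkene is kept, and the vinylic C–Cl bonds do not react with magnesium or copper reagents at this temperature.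

Step 12
Reactants: 6 (4S,5S)-5-ethenyl-2,2,4-trimethyl-4-(4-methylpent-3-en-1-yl)-1,3-dioxolane; 18 1-[(2E)-7,7-dichloro-3-methylhepta-2,6-dien-1-yl]-2,5-dimethoxy-3-methylbenzene
Product: 20 1-{(2E,6Z)-7-chloro-3-methyl-9-[(4S,5S)-2,2,5-trimethyl-5-(4-methylpent-3-en-1-yl)-1,3-dioxolan-4-yl]nona-2,6-dien-1-yl}-2,5-dimethoxy-3-methylbenzene, via B-alkyl borane 19 (not isolated)
Conditions: 6 (1.3 equiv), 9-BBN (0.5 M in THF), 0 °C to rt; then 18, Pd2(dba)3 (2.5 mol %), XantPhos (5 mol %), KF, K3PO4, THF, 65 °C
Reagents that add atoms: none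
Why: 9-BBN adds anti-Markovnikov to the vinyl group of 6, the only monosubstituted alkene, and leaves the trisubstituted C14'=C15' alkene alone, which gives primary borane 19 with boron on C8'. Zerovalent palladium carrying the wide-bite-angle ligand XantPhos then inserts into the C7'–Cl bond of 18 that lies trans to the C5' methylene (cis to H on C6'), the less hindered of the two, the fluoride/phosphate-activated borate hands over the C8' alkyl group, and reductive elimination forms C7'–C8' with retention. The closest known reaction type is the B-alkyl Suzuki–Miyaura monocoupling of 1,1-dichloro-1-alkenes with 9-alkyl-9-BBN reagents, which gives (Z)-chloroalkenes. No ring is closed and no stereocentre is made; the stereochemical element created is the C6'=C7' geometry, controlled by the steric difference between the two C–Cl bonds, while C10' and C11' sit untouched in the dioxolane ring. The step needs mono- over double coupling, secured because the remaining C–Cl bond is cis to the chain, more hindered and on a more electron-rich alkene, and it needs freedom from beta-hydride loss, secured by the fast reductive elimination of the wide-bite-angle complex.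

Step 13
Reactants: 20 the (6Z)-7-chloro coupling product
Product: 21 1-{(2E,6E)-3,7-dimethyl-9-[(4S,5S)-2,2,5-trimethyl-5-(4-methylpent-3-en-1-yl)-1,3-dioxolan-4-yl]nona-2,6-dien-1-yl}-2,5-dimethoxy-3-methylbenzene
Conditions: Me2Zn (2 equiv), Pd(PtBu3)2 (5 mol %), THF, 50 °C
Reagents that add atoms: dimethylzinc C[Zn]C
Why: Negishi coupling of an alkenyl chloride: the bulky electron-rich phosphine lets zerovalent palladium insert into the remaining hindered C7'–Cl bond, and insertion, transmetalation from zinc and reductive elimination all run with retention, so CH3 should end cis to C5' and the alkene 6'E.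

Step 14
Reactants: 21 the hydroquinone dimethyl ether acetonide
Product: 22 2-{(2E,6E)-3,7-dimethyl-9-[(4S,5S)-2,2,5-trimethyl-5-(4-methylpent-3-en-1-yl)-1,3-dioxolan-4-yl]nona-2,6-dien-1-yl}-6-methylcyclohexa-2,5-diene-1,4-dione
Conditions: (NH4)2Ce(NO3)6 (2.5 equiv), MeCN/H2O 3:1, 0 °C
Reagents that add atoms: water O
Why: Oxidative demethylation of a 1,4-dimethoxybenzene by tetravalent cerium: two one-electron oxidations with attack of water at the two oxygen-bearing ring carbons expel two MeOH and should give the quinone faster than the isolated alkenes or the dioxolane ring react.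

Step 15
Reactants: 22 the quinone acetonide
Product: 23 2-[(2E,6E,10S,11S)-10,11-dihydroxy-3,7,11,15-tetramethylhexadeca-2,6,14-trien-1-yl]-6-methylcyclohexa-2,5-diene-1,4-dione (target)
Conditions: AcOH/H2O 4:1, 40 °C
Reagents that add atoms: none
Why: Acid-catalysed acetal hydrolysis cleaves C–O only at the acetal carbon, so C10' and C11' keep their oxygen atoms and their S configuration, and the weak acid should spare the quinone, the tertiary alcohol and the alkenes.

**Compound list**

| No. | Name | SMILES | Role |
|---|---|---|---|
| 1 | nerol, (2Z)-3,7-dimethylocta-2,6-dien-1-ol | CC(C)=CCC/C(C)=C\CO | starting material |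
| 2 | (2R,3S)-2,3-epoxynerol | CC(C)=CCC[C@]1(C)O[C@@H]1CO | intermediate |
| 3 | (2S)-6-methyl-2-[(2S)-oxiran-2-yl]hept-5-en-2-ol (Payne isomer) | CC(C)=CCC[C@](C)(O)[C@@H]1CO1 | intermediate |
| 4 | dimethyl[(3S,4S)-4-hydroxy-4,8-dimethyl-3-oxidonon-7-en-1-yl]sulfonium (betaine) | CC(C)=CCC[C@](C)(O)[C@@H]([O-])CC[S+](C)C | intermediate |
| 5 | (3S,4S)-4,8-dimethylnona-1,7-diene-3,4-diol | CC(C)=CCC[C@](C)(O)[C@@H](O)C=C | intermediate |
| 6 | (4S,5S)-5-ethenyl-2,2,4-trimethyl-4-(4-methylpent-3-en-1-yl)-1,3-dioxolane | CC(C)=CCC[C@]1(C)OC(C)(C)O[C@H]1C=C | intermediate |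
| 7 | geranyl acetate | CC(C)=CCC/C(C)=C/COC(C)=O | starting material |
| 8 | 6,7-epoxygeranyl acetate (racemic) | CC1(C)OC1CC/C(C)=C/COC(C)=O | intermediate |
| 9 | (2E)-6,7-dihydroxy-3,7-dimethyloct-2-en-1-yl acetate (racemic) | CC(C)(O)C(O)CC/C(C)=C/COC(C)=O | intermediate |
| 10 | (2E)-3-methyl-6-oxohex-2-en-1-yl acetate | O=CCC/C(C)=C/COC(C)=O | intermediate |
| 11 | (2E)-7,7-dichloro-3-methylhepta-2,6-dien-1-yl acetate | ClC(Cl)=CCC/C(C)=C/COC(C)=O | intermediate |
| 12 | (2E)-7,7-dichloro-3-methylhepta-2,6-dien-1-ol | ClC(Cl)=CCC/C(C)=C/CO | intermediate |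
| 13 | (5E)-7-bromo-1,1-dichloro-5-methylhepta-1,5-diene | ClC(Cl)=CCC/C(C)=C/CBr | intermediate |
| 14 | 4-methoxy-2-methylphenol | COc1ccc(O)c(C)c1 | starting material |
| 15 | 2-bromo-4-methoxy-6-methylphenol | COc1cc(C)c(O)c(Br)c1 | intermediate |
| 16 | 1-bromo-2,5-dimethoxy-3-methylbenzene | COc1cc(C)c(OC)c(Br)c1 | intermediate |
| 17 | (2,5-dimethoxy-3-methylphenyl)magnesium bromide | COc1cc(C)c(OC)c([Mg]Br)c1 | intermediate |
| 18 | 1-[(2E)-7,7-dichloro-3-methylhepta-2,6-dien-1-yl]-2,5-dimethoxy-3-methylbenzene | COc1cc(C)c(OC)c(C/C=C(\C)CCC=C(Cl)Cl)c1 | intermediate |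
| 19 | 9-{2-[(4S,5S)-2,2,5-trimethyl-5-(4-methylpent-3-en-1-yl)-1,3-dioxolan-4-yl]ethyl}-9-borabicyclo[3.3.1]nonane | CC(C)=CCC[C@]1(C)OC(C)(C)O[C@H]1CCB1C2CCCC1CCC2 | intermediate |
| 20 | (2E,6Z)-7-chloro coupling product (name in step 12) | CC(C)=CCC[C@]1(C)OC(C)(C)O[C@H]1CC/C(Cl)=C/CC/C(C)=C/Cc1cc(OC)cc(C)c1OC | intermediate |
| 21 | (2E,6E)-hydroquinone dimethyl ether acetonide (name in step 13) | CC(C)=CCC[C@]1(C)OC(C)(C)O[C@H]1CC/C(C)=C/CC/C(C)=C/Cc1cc(OC)cc(C)c1OC | intermediate |
| 22 | quinone acetonide (name in step 14) | CC(C)=CCC[C@]1(C)OC(C)(C)O[C@H]1CC/C(C)=C/CC/C(C)=C/CC1=CC(=O)C=C(C)C1=O | intermediate |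
| 23 | 2-[(2E,6E,10S,11S)-10,11-dihydroxy-3,7,11,15-tetramethylhexadeca-2,6,14-trien-1-yl]-6-methylcyclohexa-2,5-diene-1,4-dione | CC(C)=CCC[C@](C)(O)[C@@H](O)CC/C(C)=C/CC/C(C)=C/CC1=CC(=O)C=C(C)C1=O | target |

**Step count**

- Total step count: 15.
- Longest linear sequence: 10 steps (4, 5, 6, 7, 8, 11, 12, 13, 14, 15).

**Steps most likely to fail**

1. **Step 12.**
   - What may go wrong: slow insertion of zerovalent palladium into the C–Cl bond, a second coupling at the remaining chloride, base-induced loss of HCl from the dichloroalkene, or protodeboronation of the borane.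
   - Fallback: boron is replaced by zinc, so the nucleophile is an isolated precursor and the coupling needs no base. This is the Negishi trans-selective monoalkylation of 1,1-dichloroalkenes.
   - It sets out from 6. Hydroboration to 19 and oxidation (NaOH, H2O2) should give the primary alcohol F1.
   - Appel iodination (I2, PPh3, imidazole, CH2Cl2) should give the primary iodide F2.
   - Zinc insertion (Zn dust, LiCl, THF) should give the alkylzinc iodide F3.
   - Coupling of F3 with 18 under PdCl2(DPEphos) in THF/DMF should form the same C7'–C8' bond at the chloride trans to C5'. The fallback comes back to the route at 20.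

2. **Step 2.**
   - What may go wrong: a slow or unfavourable Payne shift of the lithium alkoxide in THF, so that the ylide decays or attacks the trisubstituted oxirane before the terminal oxirane is formed.
   - Fallback: the Payne equilibrium is drained in water by a thiolate, and the terminal oxirane is then made as an isolated compound.
   - It sets out from 2. PhSH added slowly to aqueous NaOH/t-BuOH at 70 °C should give the sulfide diol F4, with the same inversion at C2.
   - S-methylation (Me3OBF4, CH2Cl2) should give the sulfonium tetrafluoroborate F5.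
   - NaH in THF should close the C10' alkoxide onto the CH2–S carbon to give 3, now isolated.
   - 3 is treated at once with Me3S+ I−/n-BuLi as in step 2. If the Payne shift is slow in THF, that same slowness keeps 3 from reverting. The fallback comes back to the route at 5.

3. **Step 13.**
   - What may go wrong: sluggish oxidative addition into the hindered, electron-rich trisubstituted C–Cl bond, or erosion of the alkene geometry during a slow coupling.
   - Fallback: the methyl group is put on C7' before the union, and a stereodefined alkenyl iodide takes the place of the dichloroalkene.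
   - It sets out from 18. n-BuLi (2.2 equiv, THF, −78 °C to 0 °C) and then MeI should give the methyl alkyne F6.
   - Hydrozirconation with excess Cp2Zr(H)Cl (THF, 40 °C; equilibration moves zirconium to the methyl-bearing carbon) and then I2 should give the (E)-alkenyl iodide F7.
   - B-alkyl Suzuki–Miyaura coupling of F7 with 19 (made from 6 as in step 12; PdCl2(dppf), AsPh3, Cs2CO3, DMF/THF/H2O, rt) should form C7'–C8' with retention. The fallback passes by 20 and comes back to the route at 21.

**Further compounds**

F1 | step 12 | 2-[(4S,5S)-2,2,5-trimethyl-5-(4-methylpent-3-en-1-yl)-1,3-dioxolan-4-yl]ethan-1-ol | CC(C)=CCC[C@]1(C)OC(C)(C)O[C@H]1CCO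
F2 | step 12 | (4S,5S)-5-(2-iodoethyl)-2,2,4-trimethyl-4-(4-methylpent-3-en-1-yl)-1,3-dioxolane | CC(C)=CCC[C@]1(C)OC(C)(C)O[C@H]1CCI
F3 | step 12 | {2-[(4S,5S)-2,2,5-trimethyl-5-(4-methylpent-3-en-1-yl)-1,3-dioxolan-4-yl]ethyl}zinc iodide | CC(C)=CCC[C@]1(C)OC(C)(C)O[C@H]1CC[Zn]I
F4 | step 2 | (2R,3S)-3,7-dimethyl-1-(phenylsulfanyl)oct-6-ene-2,3-diol | CC(C)=CCC[C@](C)(O)[C@@H](O)CSc1ccccc1
F5 | step 2 | [(2R,3S)-2,3-dihydroxy-3,7-dimethyloct-6-en-1-yl](methyl)phenylsulfonium tetrafluoroborate (mixture at sulfur) | CC(C)=CCC[C@](C)(O)[C@@H](O)C[S+](C)c1ccccc1.F[B-](F)(F)F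
F6 | step 13 | 2,5-dimethoxy-1-methyl-3-[(2E)-3-methyloct-2-en-6-yn-1-yl]benzene | CC#CCC/C(C)=C/Cc1cc(OC)cc(C)c1OC
F7 | step 13 | 1-[(2E,6E)-7-iodo-3-methylocta-2,6-dien-1-yl]-2,5-dimethoxy-3-methylbenzene | C/C(I)=C\CC/C(C)=C/Cc1cc(OC)cc(C)c1OC
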